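**Retrosynthetic overview**
1. Target ⇐ double Swern oxidation (C12-OH and C11-OTES) ⇐ Riley oxidation of the C12 methyl ⇐ 6α-O-acetylation.
2. 6α-O/9α-OH/Δ7 ⇐ singlet-oxygen [4+2] on a homoannular drima-6,8-diene from the α face, then O–O reduction.
3. Drima-6,8-diene ⇐ Δ7-drimene by selenium-mediated dehydrogenation.
4. Both rings in one operation (ring A, then ring B) ⇐ proton-initiated head-to-tail bicyclisation of an (8R)-8-acetoxy farnesyl-type acetate; the C8 acetate (future C1) is meant to control C5, C9 and C10.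
5. Acyclic precursor ⇐ geranyl acetate (allylic oxidation) plus a 3-methylbut-3-enyl Grignard reagent (catalytic asymmetric addition).

Assumption: the SMILES is read as 1β,6α-diacetoxy-9α-hydroxydrim-7-ene-11,12-dial, (1R,5S,6S,9S,10R); drimane numbering is used for bicyclic compounds (ring carbons C1–C10, C11 on C9, C12 on C8, α = face opposite the C10 methyl).

**Step 1**
Reactants: 1 geranyl acetate
Product: 2 (2E,6E)-3,7-dimethyl-8-oxoocta-2,6-dien-1-yl acetate
Conditions: SeO2 (1.3 equiv), 95% EtOH, reflux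
Reagents that add atoms: selenium dioxide O=[Se]=O
Why: Riley allylic oxidation (ene reaction then [2,3]-shift) at the E-methyl of the electron-rich terminal olefin, the 2,3-olefin being deactivated by its allylic acetate, taken through to the (E)-enal.

**Step 2**
Reactants: 2 (2E,6E)-3,7-dimethyl-8-oxoocta-2,6-dien-1-yl acetate; 3 4-bromo-2-methylbut-1-ene
Product: 6 (2E,6E,8R)-8-hydroxy-3,7,11-trimethyldodeca-2,6,11-trien-1-yl acetate, via Grignard reagent 4 (not isolated), via alkyltitanium triisopropoxide 5 (not isolated)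
Conditions: 3, Mg, THF, 25 °C; Ti(OiPr)4 (excess), CH2Cl2, −78 °C; then 2, (R)-3-(3,5-diphenylphenyl)-H8-BINOL (3 mol %), 0 °C
Reagents that add atoms: 4-bromo-2-methylbut-1-ene (3) C=C(C)CCBr
Why: Ti/H8-BINOL-catalysed enantioselective Grignard (alkyltitanium) 1,2-addition to an α-substituted enal, the ligand enantiomer being the one that delivers the alkyl group to the Re face to give the 8R carbinol, while RTi(OiPr)3 leaves the acetate untouched.

**Step 3**
Reactants: 6 (2E,6E,8R)-8-hydroxy-3,7,11-trimethyldodeca-2,6,11-trien-1-yl acetate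
Product: 7 (2E,6E,8R)-3,7,11-trimethyldodeca-2,6,11-triene-1,8-diyl diacetate
Conditions: Ac2O, DMAP (cat.), pyridine, CH2Cl2, 0 °C
Reagents that add atoms: acetic anhydride CC(=O)OC(C)=O
Why: Standard DMAP-catalysed O-acetylation; the stereocentre is not touched and the ester blocks ether formation with the C11 cation in the next step.

**Step 4**
Reactants: 7 (2E,6E,8R)-3,7,11-trimethyldodeca-2,6,11-triene-1,8-diyl diacetate
Product: 8 1β,11-diacetoxydrim-7-ene
Conditions: FSO3H (6 equiv), 2-nitropropane, −78 °C, 30 min; Et3N quench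
Reagents that add atoms: none
Why: Proposed new method: Markovnikov protonation of the isopropenyl group (the only olefin not deactivated by an allylic acetate) gives the tertiary C4 cation, which is captured by the 6E and then the 2E olefin through a chair–chair transition state (ring A, then ring B, both anti additions) before loss of H7, the closest known reaction being the superacid bicyclisation of farnesyl acetate to drimenyl acetate (biomimetic cationic polyene cyclisation); the O-protonated C8 acetate cannot ionise or act as a neighbouring group and takes the equatorial site of the forming ring A, so the 8R centre sets 10β-Me, 5α-H and 9β-CH2OAc (1R,5S,9S,10S).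

**Step 5**
Reactants: 8 1β,11-diacetoxydrim-7-ene
Product: 12 1β,11-diacetoxydrima-6,8-diene, via chloro selenide 9 (not isolated), via selenoxide 10 (not isolated), via allylic chloride 11 (not isolated)
Conditions: PhSeCl, CH2Cl2, −78 °C; 30% H2O2, pyridine, 0 → 25 °C; DBU, 50 °C
Reagents that add atoms: none
Why: Markovnikov trans-diaxial selenochlorination of the trisubstituted olefin, selenoxide syn-elimination (only C6 carries a syn hydrogen) and E2 loss of HCl (H9α anti to 8β-Cl) give the homoannular diene; C9 becomes sp2 and no new stereocentre forms.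

**Step 6**
Reactants: 12 1β,11-diacetoxydrima-6,8-diene
Product: 13 1β-acetoxydrima-6,8-dien-11-ol
Conditions: K2CO3 (0.3 equiv), MeOH, 0 °C
Reagents that add atoms: none
Why: Zemplén-type transesterification removes the unhindered primary allylic acetate much faster than the neopentyl-like secondary 1β-acetate flanked by the quaternary C10.

**Step 7**
Reactants: 13 1β-acetoxydrima-6,8-dien-11-ol
Product: 14 1β-acetoxy-11-(triethylsilyloxy)drima-6,8-diene
Conditions: TESCl, imidazole, CH2Cl2, 0 °C
Reagents that add atoms: chlorotriethylsilane CC[Si](Cl)(CC)CC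
Why: Standard silylation of the primary alcohol; TES is orthogonal to the acetates and can be oxidised off directly in step 11.

**Step 8**
Reactants: 14 1β-acetoxy-11-(triethylsilyloxy)drima-6,8-diene
Product: 16 1β-acetoxy-11-(triethylsilyloxy)drim-7-ene-6α,9α-diol, via endoperoxide 15 (not isolated)
Conditions: O2, TPP (1 mol %), hν (visible), CH2Cl2, −30 °C; then thiourea, MeOH, 25 °C
Reagents that add atoms: dioxygen O=O
Why: Singlet-oxygen [4+2] cycloaddition to the s-cis-locked diene occurs on the α face (the β face is blocked by the axial C10 and C4β methyls), setting 6α-O and 9α-O together and placing the olefin at C7=C8, and thiourea then cleaves only the O–O bond.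

**Step 9**
Reactants: 16 1β-acetoxy-11-(triethylsilyloxy)drim-7-ene-6α,9α-diol
Product: 17 1β,6α-diacetoxy-11-(triethylsilyloxy)drim-7-en-9α-ol
Conditions: Ac2O, DMAP (cat.), pyridine, CH2Cl2, 0 °C
Reagents that add atoms: acetic anhydride CC(=O)OC(C)=O
Why: DMAP-catalysed acetylation of the secondary allylic 6α-OH with retention; the tertiary 9α-OH is not acylated under these conditions.

**Step 10**
Reactants: 17 1β,6α-diacetoxy-11-(triethylsilyloxy)drim-7-en-9α-ol
Product: 18 1β,6α-diacetoxy-11-(triethylsilyloxy)drim-7-ene-9α,12-diol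
Conditions: SeO2 (0.5 equiv), t-BuOOH (5.5 M in decane, 4 equiv), CH2Cl2, 35 °C
Reagents that add atoms: selenium dioxide O=[Se]=O (catalytic, transfers the O); tert-butyl hydroperoxide CC(C)(C)OO (terminal source of the O)
Why: Riley oxidation at the only allylic C–H on the more substituted olefin carbon (the C12 methyl; C9 has no H), the same olefin type as in the known oxidation of prenyl acetate; any 12-aldehyde formed is carried on, since the silylated C11 oxygen prevents lactol formation.

**Step 11**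
Reactants: 18 1β,6α-diacetoxy-11-(triethylsilyloxy)drim-7-ene-9α,12-diol
Product: 19 target
Conditions: (COCl)2, DMSO, CH2Cl2, −78 → −40 °C; Et3N, −78 → −30 °C
Reagents that add atoms: none
Why: Swern oxidation converts the allylic 12-OH and, by direct attack of the chlorosulfonium ion on the primary TES ether, the C11 oxygen into aldehydes in one operation, so no lactol or lactone can form; acetates and the tertiary alcohol survive at low temperature.

**Compound list**
1 | geranyl acetate | CC(=O)OC/C=C(\C)CCC=C(C)C | starting material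
2 | (2E,6E)-3,7-dimethyl-8-oxoocta-2,6-dien-1-yl acetate | CC(=O)OC/C=C(\C)CC/C=C(\C)C=O | intermediate
3 | 4-bromo-2-methylbut-1-ene | C=C(C)CCBr | starting material
4 | (3-methylbut-3-en-1-yl)magnesium bromide | C=C(C)CC[Mg]Br | intermediate
5 | triisopropoxy(3-methylbut-3-en-1-yl)titanium | C=C(C)CC[Ti](OC(C)C)(OC(C)C)OC(C)C | intermediate
6 | (2E,6E,8R)-8-hydroxy-3,7,11-trimethyldodeca-2,6,11-trien-1-yl acetate | CC(=O)OC/C=C(\C)CC/C=C(\C)[C@H](O)CCC(C)=C | intermediate
7 | (2E,6E,8R)-3,7,11-trimethyldodeca-2,6,11-triene-1,8-diyl diacetate | CC(=O)OC/C=C(\C)CC/C=C(\C)[C@H](OC(C)=O)CCC(C)=C | intermediate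
8 | 1β,11-diacetoxydrim-7-ene, (1R,5S,9S,10S) | C1C=C(C)[C@H](COC(C)=O)[C@@]2(C)[C@H](OC(C)=O)CCC(C)(C)[C@H]12 | intermediate
9 | 1β,11-diacetoxy-8β-chloro-7α-(phenylselanyl)drimane | C1[C@@H]([Se]c3ccccc3)[C@](C)(Cl)[C@H](COC(C)=O)[C@@]2(C)[C@H](OC(C)=O)CCC(C)(C)[C@H]12 | intermediate
10 | 1β,11-diacetoxy-8β-chloro-7α-(phenylseleninyl)drimane | C1[C@@H]([Se](=O)c3ccccc3)[C@](C)(Cl)[C@H](COC(C)=O)[C@@]2(C)[C@H](OC(C)=O)CCC(C)(C)[C@H]12 | intermediate
11 | 1β,11-diacetoxy-8β-chlorodrim-6-ene | C1=C[C@](C)(Cl)[C@H](COC(C)=O)[C@@]2(C)[C@H](OC(C)=O)CCC(C)(C)[C@H]12 | intermediate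
12 | 1β,11-diacetoxydrima-6,8-diene (5α-H, 10β-Me) | C1=CC(C)=C(COC(C)=O)[C@@]2(C)[C@H](OC(C)=O)CCC(C)(C)[C@H]12 | intermediate
13 | 1β-acetoxydrima-6,8-dien-11-ol | C1=CC(C)=C(CO)[C@@]2(C)[C@H](OC(C)=O)CCC(C)(C)[C@H]12 | intermediate
14 | 1β-acetoxy-11-(triethylsilyloxy)drima-6,8-diene | C1=CC(C)=C(CO[Si](CC)(CC)CC)[C@@]2(C)[C@H](OC(C)=O)CCC(C)(C)[C@H]12 | intermediate
15 | 1β-acetoxy-6α,9α-epidioxy-11-(triethylsilyloxy)drim-7-ene | O3[C@H]1C=C(C)[C@](O3)(CO[Si](CC)(CC)CC)[C@@]2(C)[C@H](OC(C)=O)CCC(C)(C)[C@H]12 | intermediate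
16 | 1β-acetoxy-11-(triethylsilyloxy)drim-7-ene-6α,9α-diol | O[C@H]1C=C(C)[C@](O)(CO[Si](CC)(CC)CC)[C@@]2(C)[C@H](OC(C)=O)CCC(C)(C)[C@H]12 | intermediate
17 | 1β,6α-diacetoxy-11-(triethylsilyloxy)drim-7-en-9α-ol | CC(=O)O[C@H]1C=C(C)[C@](O)(CO[Si](CC)(CC)CC)[C@@]2(C)[C@H](OC(C)=O)CCC(C)(C)[C@H]12 | intermediate
18 | 1β,6α-diacetoxy-11-(triethylsilyloxy)drim-7-ene-9α,12-diol | CC(=O)O[C@H]1C=C(CO)[C@](O)(CO[Si](CC)(CC)CC)[C@@]2(C)[C@H](OC(C)=O)CCC(C)(C)[C@H]12 | intermediate
19 | 1β,6α-diacetoxy-9α-hydroxydrim-7-ene-11,12-dial, (1R,5S,6S,9S,10R) | CC(=O)O[C@H]1C=C(C=O)[C@](O)(C=O)[C@@]2(C)[C@H](OC(C)=O)CCC(C)(C)[C@H]12 | target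

**Totals**
Total steps: 11. Longest linear sequence: 11 steps (from geranyl acetate 1; the Grignard reagent is made in the flask in step 2).

**Three steps most likely to fail**

Step 4 (bicyclisation). The cation that develops at C10 is β to the protonated acetate, so ring closure is slowed. The equatorial preference of the C1 acetate is also opposed by A(1,2) contact with the C10 methyl, so the diastereoselectivity is not known in advance. Fallback, from 7 back to 8: replace proton initiation by mercurinium initiation, which works on the neutral, unprotonated diacetate. Hg(OTf)2·PhNMe2 in MeNO2 at −20 °C, then aqueous NaCl, gives the alkylmercury chloride 1β,11-diacetoxy-13-(chloromercurio)drim-7-ene F1 (C4 epimers). Reductive demercuration with NaBH4/NaOH turns CH2HgCl into the second C4 methyl and gives 8.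

Step 5 (diene formation). The regiochemistry of the HCl loss is not secure, and the 6,8-diene places C11 in the plane next to the 1β-acetate (peri strain). Fallback, from 8 back to 12: mCPBA/NaHCO3 epoxidises the α face to 7α,8α-epoxy-1β,11-diacetoxydrimane F2. Catalytic TsOH in benzene at 60 °C opens it at C8 with loss of H9 to 1β,11-diacetoxydrim-8-en-7α-ol F3, which is not isolated. F3 dehydrates through the C7–C8–C9 allyl cation (loss of H6) to 12.

Step 10 (Riley oxidation of a deactivated olefin with an acid-labile TES ether present). Fallback, from 17 back to 18: Wohl–Ziegler bromination (NBS, AIBN, PhCF3, 80 °C) attacks the only unhindered allylic C–H and gives 12-bromo-1β,6α-diacetoxy-11-(triethylsilyloxy)drim-7-en-9α-ol F4. Silver-assisted hydrolysis (AgOTf, 2,6-lutidine, aqueous acetone) then gives 18.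

**Further compounds**
F1 | step 4 | 1β,11-diacetoxy-13-(chloromercurio)drim-7-ene (C4 epimers) | C1C=C(C)[C@H](COC(C)=O)[C@@]2(C)[C@H](OC(C)=O)CCC(C)(C[Hg]Cl)[C@H]12
F2 | step 5 | 7α,8α-epoxy-1β,11-diacetoxydrimane | C1[C@H]3O[C@@]3(C)[C@H](COC(C)=O)[C@@]2(C)[C@H](OC(C)=O)CCC(C)(C)[C@H]12
F3 | step 5 | 1β,11-diacetoxydrim-8-en-7α-ol | C1[C@@H](O)C(C)=C(COC(C)=O)[C@@]2(C)[C@H](OC(C)=O)CCC(C)(C)[C@H]12
F4 | step 10 | 12-bromo-1β,6α-diacetoxy-11-(triethylsilyloxy)drim-7-en-9α-ol | CC(=O)O[C@H]1C=C(CBr)[C@](O)(CO[Si](CC)(CC)CC)[C@@]2(C)[C@H](OC(C)=O)CCC(C)(C)[C@H]12
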